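## Structural features

The target is a labdane: a trans-fused decalin (ring A = C1–C5 and C10, with the gem-dimethyl carbon C4; ring B = C5–C10) carrying the angular methyl C20 on C10, a tertiary acetate and the methyl C17 on C8, and on C9 the chain C11–C16 that ends in the C15 carboxylic acid. Four of the five stereocentres are contiguous on ring B (C5, C10, C9, C8): C10 is quaternary, C8 is fully substituted, and C5 lies between the two quaternary carbons C4 and C10. The fifth stereocentre, C13, is isolated on the chain and cannot be controlled from the ring. C20, C17 and C11 are all on the β face, while H5, H9 and the C8 oxygen are α, so the two ring B methyl groups are syn-diaxial and the oxygen is equatorial. The tertiary acetate is the fragile group: it is slow to form, it is lost by elimination under acid or heat, and it must coexist with a free acid. The real difficulties are the C4–C5 bond with trans ring fusion, the sense of the C8 carbinol, and C13. The key step exploits the C9–C10 pair of ring B: the cis relation of C11 and C20 is the cis relation of two substituents on a trisubstituted C9=C10 double bond of an enal whose formyl carbon is C1 and whose β-substituent is the complete chain with C13 already in place. A [4+2] cycloaddition of a four-carbon diene (C5–C8) across that bond closes ring B and sets both centres.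

## Logic of the disconnections

- **31 ⇒ 29.** The O8–acyl bond is cut last because the tertiary acetate is the most labile group. The forward step must acylate a hindered tertiary hydroxyl next to a free carboxyl without dehydration; the carboxyl is tied up transiently as 30.
- **29 ⇒ 27.** The C15 acid is taken back to the primary alcohol, so that C15 passes the organometallic steps as an ether. The forward oxidation (through 28) must leave the tertiary hydroxyl alone.
- **27 ⇒ 25.** A carbonyl is put back on C3 and the silyl group on O15. The C3 oxygen is what remains of the carboxyl carbon that brings C4 to C5. The forward step (through 26) must deoxygenate a ketone beside a quaternary carbon; the same hot alkali is expected to free O15.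
- **25 ⇒ 24.** The C1=C2 and C6=C7 double bonds are restored. They are left by the ring closure and by the sigmatropic step. The forward hydrogenation creates no stereocentre but must not break the allylic C8–O bond.
- **24 ⇒ 23.** Ring A is opened at C1=C2 (metathesis retron). This reduces the bicycle to ring B with two arms, trans on C10 and C5. The forward step needs a vinyl ketone and a neopentylic vinyl group to close a six-membered ring.
- **23 ⇒ 21.** The C2–C3 bond is cut to a carboxylic acid. The forward step (through 22) needs a single addition of a vinyl nucleophile to a hindered carboxylate.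
- **21 ⇒ 18.** The C4–C5 bond is cut by a Claisen retron: the C6=C7 alkene moves to C5=C6 and C3 is reattached through oxygen to C7. This is the most congested bond and carries the C5 configuration. An intermolecular conjugate addition at C5 was set aside because the face of attack on the 4,4-disubstituted enone depends on which C10 substituent is pseudoaxial and could not be predicted. A later acid closure through an isopropenyl group was set aside because that group would rather attack the ketone in a carbonyl-ene sense. The sigmatropic route (through 19 and 20) transfers the configuration of C7–O to C5, makes the C4 quaternary centre, and removes the C7 oxygen in the same step. It demands a 7β oxygen.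
- **18 ⇒ 16 + 17.** The ester C–O bond is cut; C3, C4, C18 and C19 come from 17. The forward step must distinguish the secondary from the tertiary hydroxyl.
- **16 ⇒ 15.** The C7 carbinol goes back to the ketone. The forward reduction must deliver hydride to the α face.
- **15 ⇒ 13 ⇒ 11.** The C8–O bond and then the C8–C17 bond are cut. C8 is the α' carbon of a cross-conjugated enone whose γ carbon (C10) is quaternary, so it is the only enolisable position and both substituents enter regiospecifically (through 14 and 12). Carbon first and oxygen second is required, because the second electrophile enters anti to the C9 chain and must be the oxygen.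
- **11 ⇒ 10.** The enone is taken back to the silyl enol ether; the position of the double bond is inherited from the cycloaddition.
- **10 ⇒ 9.** The vinyl group is taken back to the formyl group. While C1 is an alkene the C7 ketone stays masked; the extra methylene leaves as ethene at 24.
- **9 ⇒ 6 + 8.** The C5–C10 and C8–C9 bonds are cut (Diels–Alder retron: 4-oxygenated cyclohexene with cis 1,2-substituents). This removes ring B and two stereocentres and leaves an acyclic enal that already holds C1, C9–C16 and C20. The forward step needs face control by a catalyst and para regiochemistry.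
- **6 ⇒ 4 + 5.** The C9=C10 double bond is cut (Wittig). The forward step must give the (E) isomer, since this geometry becomes the cis C11/C20 relation.
- **4 ⇒ 2 ⇒ 1 and 8 ⇒ 7.** The C=C bond of 2 is the latent aldehyde (through 3), and 2 is the silyl ether of 1, which supplies C13 from the chiral pool. 8 is the O-silylated enol of 7.

## Other disconnections considered

**Alternative 1:** The cut is C3–C4 in ring A, with C4 and its two methyl groups taken from the cyclobutane of a pinane-type bicyclic ketone of the chiral pool. Forward, a Lewis acid (EtAlCl2 or TiCl4) on the C8 ketone breaks the strained C4–C7 bond, and the tertiary C4 cation is trapped at C3 by a (Z)-vinylsilane arm on C10. This closes ring A and gives methyl (13S)-8-oxo-17-norlabd-2-en-15-oate A1.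
- In its favour: C4 comes ready-made, C5 is inherited from a bridgehead, and the quaternary bond forms in one step. The carbonyl of A1 is on C8, the carbon that is oxygenated in the target. On oxygen placement and on the steps spent on ring A, this alternative is better than the chosen plan.
- Against it: the substrate must already hold the C10 quaternary centre, the vinylsilane arm and the whole C9 chain with C13, each added by a separate stereocontrolled alkylation. The C4 cation can lose a proton to an isopropenyl or isopropylidene group before a weakly nucleophilic vinylsilane captures it. From A1, direct methyl addition to the C8 ketone should come from the α face (the β face is covered by C20) and give the 8β-alcohol, so an indirect methylenation, epoxidation and hydride opening would have to be fitted around the C15 ester.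
- Comparison: on structure, the alternative maps C4 and C8 better and the chosen plan maps C9, C10 and C13 better. On mechanism, a cationic fragmentation–cyclisation with competing elimination stands against a concerted cycloaddition and a concerted sigmatropic shift, whose outcome is easier to foresee. On step economy the two are about equal.

**Alternative 2:** The cut removes C7 from ring B (C6–C7 and C7–C8) and leads back to a trans-hydrindanone in which C6 and C8 are bonded. Forward, the enol ether C6=C8 is cyclopropanated with Et2Zn/CH2I2 and the siloxycyclopropane is opened with FeCl3. This inserts CH2 as C7 and gives the trans-fused 6-en-8-one A2.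
- In its favour: the ring expansion is regiospecific, and the trans fusion and C4 are in place before the key step. The carbonyl is on C8 with only C9 enolisable. Carbonyl placement is better than in the chosen plan, and the reliability of the key step is its equal.
- Against it: A2 has neither the C9 chain nor C17. The chain with C13 would have to be attached by alkylating a neopentylic C9 enolate with an unactivated primary halide, a slow reaction open to O-alkylation, with C9 set only by later equilibration. The enantiopure hydrindanone needs its own multi-step synthesis. The C8 methyl carbinol raises the same facial problem as in Alternative 1.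
- Comparison: on structure, three stereocentres (C8, C9, C13) stay open after the key step, whereas the chosen plan has fixed C9, C10 and C13 by step 5. On mechanism, the key step is sound but the alkylation that follows is weak. On step economy it is worse than the chosen plan.

**Alternative 3:** The cut is C8–C9 of ring B. Forward, SmI2 (divalent samarium) with HMPA reduces a C8 methyl ketone, on a chain from C5, to its ketyl. The ketyl adds 6-exo to C9 of an enoate on C10 and gives the tertiary alcohol A3.
- In its favour: the C8 carbinol with C17 and the C9 centre arise together, with the anti relation of oxygen and ester arm that such cyclisations normally show and that the target needs. No oxygen has to be moved. On the C8/C9 pair this is better than the chosen plan, which spends steps 8 to 10 on it.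
- Against it: A3 ends at C12, so C13–C16 with the C13 stereocentre must be added afterwards by a chiral four-carbon fragment, with the tertiary alcohol protected. The substrate needs ring A with trans-related arms on C5 and C10, which is the C4–C5–C10 problem again. HMPA is required.
- Comparison: on structure, the chosen plan carries the full chain from step 3, which is better, and the alternative handles C8 better. On mechanism, a chelation-controlled radical-anion cyclisation and a catalyst-controlled cycloaddition are equals in predictability. On step economy the alternative is equal or slightly longer once ring A and the chain are counted.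

Key step: step 5

**Remarks before the steps**

- Labdane numbering is used for all atoms; α is the face of H5, β the face of C20.
- Assumption: the facial sense of the protonated oxazaborolidine follows the usual formyl C–H···O model for 2-substituted enals. On that model the (R)-prolinol-derived catalyst gives 9. If the sense were the opposite, the (S)-catalyst would be used and nothing else would change.
- The structures of 1, 6 and 9 were checked against the target (5S,8R,9R,10S,13S): (S)-citronellol gives 13S, the (E)-enal gives cis C11/C20, and the descriptors of 9 agree. No correction was needed.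
- The only change to the precursor is the C15 protecting group: tert-butyldiphenylsilyl in place of a smaller silyl group, so that it survives the acidic steps and falls in step 16.

## Route

Step 1
Reactants: 1 (S)-citronellol
Product: 2 (3S)-1-(tert-butyldiphenylsilyloxy)-3,7-dimethyloct-6-ene
Conditions: tBuPh2SiCl, imidazole, DMF, 0 °C → rt
Reagents that add atoms: tert-butyl(chloro)diphenylsilane, CC(C)(C)[Si](Cl)(c1ccccc1)c1ccccc1
Why: Imidazole-promoted O-silylation of a primary alcohol; this silyl ether should withstand the Lewis and Brønsted acids of steps 5, 10 and 12 and is expected to be cleaved by the hot alkali of step 16.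

Step 2
Reactants: 2 (3S)-1-(tert-butyldiphenylsilyloxy)-3,7-dimethyloct-6-ene
Product: 4 (4S)-6-(tert-butyldiphenylsilyloxy)-4-methylhexanal, via secondary ozonide 3 (not isolated)
Conditions: O3, CH2Cl2, −78 °C; then PPh3, −78 °C → rt
Reagents that add atoms: ozone, [O-][O+]=O
Why: Ozonolysis of the trisubstituted alkene with reductive work-up; the stereocentre (future C13) is remote and the silyl ether is inert.

Step 3
Reactants: 4 (4S)-6-(tert-butyldiphenylsilyloxy)-4-methylhexanal; 5 2-(triphenylphosphoranylidene)propanal
Product: 6 (2E,6S)-8-(tert-butyldiphenylsilyloxy)-2,6-dimethyloct-2-enal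
Conditions: toluene, 90 °C
Reagents that add atoms: none
Why: Wittig olefination with a stabilised formyl ylide, which should give the (E)-2-methyl-2-enal; this geometry is what later places C11 and C20 cis.

Step 4
Reactants: 7 but-3-en-2-one
Product: 8 2-(triisopropylsilyloxy)buta-1,3-diene
Conditions: iPr3SiOTf, Et3N, Et2O, 0 °C → rt
Reagents that add atoms: triisopropylsilyl trifluoromethanesulfonate, CC(C)[Si](OS(=O)(=O)C(F)(F)F)(C(C)C)C(C)C
Why: Soft enolisation and O-silylation of the methyl ketone; the bulky silyl group makes the diene stable to distillation and to the acidic catalyst of step 5.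

Step 5
Reactants: 6 (2E,6S)-8-(tert-butyldiphenylsilyloxy)-2,6-dimethyloct-2-enal; 8 2-(triisopropylsilyloxy)buta-1,3-diene
Product: 9 (1S,6S)-6-[(3S)-5-(tert-butyldiphenylsilyloxy)-3-methylpentyl]-1-methyl-4-(triisopropylsilyloxy)cyclohex-3-ene-1-carbaldehyde
Conditions: (R)-3,3-diphenyl-1-(o-tolyl)tetrahydro-1H,3H-pyrrolo[1,2-c][1,3,2]oxazaborole (20 mol%), Tf2NH (18 mol%), 8 (2 equiv), CH2Cl2, −78 → −40 °C; Et3N quench
Reagents that add atoms: none
Why: This is a catalytic enantioselective Diels–Alder reaction of a 2-methyl-2-enal with a 2-silyloxybutadiene under a cationic oxazaborolidine, a known reaction class. The protonated oxazaborolidine binds the formyl oxygen of 6 at boron, and the formyl C–H···O contact together with the s-trans enal geometry holds the dienophile over one aryl group, which covers one face. Diene 8 adds to the open face through a concerted but asynchronous [4+2] transition state in which its nucleophilic CH2 terminus (C8) bonds ahead to the β-carbon C9 while C5 bonds to the α-carbon C10. Ring B closes in this one step as a six-membered ring by suprafacial cycloaddition across C5–C10 and C8–C9, leaving the C6=C7 silyl enol ether. The quaternary centre C10 is set by the catalyst, the (R)-catalyst being expected to expose the face from which CHO, C9 and CH3 appear counterclockwise. C9 is not set independently: suprafacial addition to the (E)-alkene keeps C11 and C20 cis, so its configuration follows from C10 and from step 3. The step needs para regiochemistry (oxygen on C7), which the 2-silyloxy group secures by placing the largest diene coefficient on its CH2 terminus opposite the β-carbon of the activated enal. It also needs reaction at C=C and not at C=O, which the moderate nucleophilicity of this diene favours; endo and exo modes give the same product because the diene termini are unsubstituted, and C13 is too remote to interfere.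

Step 6
Reactants: 9 (1S,6S)-6-[(3S)-5-(tert-butyldiphenylsilyloxy)-3-methylpentyl]-1-methyl-4-(triisopropylsilyloxy)cyclohex-3-ene-1-carbaldehyde
Product: 10 4-methyl-5-[(3S)-5-(tert-butyldiphenylsilyloxy)-3-methylpentyl]-1-(triisopropylsilyloxy)-4-vinylcyclohex-1-ene (methyl and side chain cis)
Conditions: Ph3PCH3Br, KN(SiMe3)2, THF, 0 °C → rt
Reagents that add atoms: methyltriphenylphosphonium bromide, C[P+](c1ccccc1)(c1ccccc1)c1ccccc1.[Br-]
Why: Wittig methylenation of a non-enolisable neopentylic aldehyde; the base-stable silyl enol ether keeps the C7 ketone masked, and the new CH2 is expelled again in step 14.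

Step 7
Reactants: 10 4-methyl-5-[(3S)-5-(tert-butyldiphenylsilyloxy)-3-methylpentyl]-1-(triisopropylsilyloxy)-4-vinylcyclohex-1-ene
Product: 11 4-methyl-5-[(3S)-5-(tert-butyldiphenylsilyloxy)-3-methylpentyl]-4-vinylcyclohex-2-en-1-one (methyl and side chain cis)
Conditions: Pd(OAc)2 (1.1 equiv), DMSO/CH2Cl2, 40 °C
Reagents that add atoms: none
Why: Saegusa–Ito oxidation: the enol ether passes its enolate to divalent palladium and β-hydride elimination from C5 gives the C5=C6 enone, its position fixed by the cycloaddition; C10 is quaternary, so the double bond cannot migrate.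

Step 8
Reactants: 11 4-methyl-5-[(3S)-5-(tert-butyldiphenylsilyloxy)-3-methylpentyl]-4-vinylcyclohex-2-en-1-one
Product: 13 4,6-dimethyl-5-[(3S)-5-(tert-butyldiphenylsilyloxy)-3-methylpentyl]-4-vinylcyclohex-2-en-1-one (C8 epimers), via lithium dienolate 12 (not isolated)
Conditions: LiN(iPr)2, THF, −78 °C; MeI, DMPU, −78 → −30 °C
Reagents that add atoms: iodomethane, CI
Why: Kinetic deprotonation of a cyclohex-2-enone occurs at the α' carbon (C8), the γ carbon C10 being quaternary; alkylation of the cross-conjugated enolate brings in C17, and the C8 configuration does not matter because C8 is planar again in step 9.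

Step 9
Reactants: 13 4,6-dimethyl-5-[(3S)-5-(tert-butyldiphenylsilyloxy)-3-methylpentyl]-4-vinylcyclohex-2-en-1-one
Product: 15 6-hydroxy-4,6-dimethyl-5-[(3S)-5-(tert-butyldiphenylsilyloxy)-3-methylpentyl]-4-vinylcyclohex-2-en-1-one (8α-OH and 8β-CH3), via potassium dienolate 14 (not isolated)
Conditions: KN(SiMe3)2, THF, −78 → −40 °C; 2-(phenylsulfonyl)-3-phenyloxaziridine, −78 °C; aq. NH4Cl
Reagents that add atoms: 2-(phenylsulfonyl)-3-phenyloxaziridine, O=S(=O)(c1ccccc1)N1OC1c1ccccc1
Why: Davis hydroxylation of the tetrasubstituted α' enolate; the oxygen should enter on the α face, anti to the C9 side chain (pseudoaxial to avoid allylic strain with C17) and away from C20, which sets C8 by substrate control.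

Step 10
Reactants: 15 6-hydroxy-4,6-dimethyl-5-[(3S)-5-(tert-butyldiphenylsilyloxy)-3-methylpentyl]-4-vinylcyclohex-2-en-1-one
Product: 16 4,6-dimethyl-5-[(3S)-5-(tert-butyldiphenylsilyloxy)-3-methylpentyl]-4-vinylcyclohex-2-ene-1,6-diol (7β-OH and 8α-OH)
Conditions: NaBH4, CeCl3·7H2O, MeOH, −78 → −40 °C
Reagents that add atoms: none
Why: Luche 1,2-reduction; hydride should attack C7 from the α face, anti to the C17 methyl on the neighbouring quaternary carbon and in line with cerium chelation between carbonyl and 8-hydroxyl, giving the 7β-alcohol whose C–O bond later directs C4 to the β face of C5.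

Step 11
Reactants: 16 4,6-dimethyl-5-[(3S)-5-(tert-butyldiphenylsilyloxy)-3-methylpentyl]-4-vinylcyclohex-2-ene-1,6-diol; 17 2-methylpropanoyl chloride
Product: 18 7β-(2-methylpropanoyloxy) 8α-trimethylsilyl ether of 16
Conditions: pyridine, DMAP (cat.), CH2Cl2, 0 °C; then N-(trimethylsilyl)imidazole, rt
Reagents that add atoms: N-(trimethylsilyl)imidazole, C[Si](C)(C)n1ccnc1
Why: Acylation distinguishes the secondary allylic from the tertiary hydroxyl by rate; the tertiary hydroxyl is then capped in the same flask so that no alkoxide sits next to the ester in step 12.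

Step 12
Reactants: 18 7β-(2-methylpropanoyloxy) 8α-trimethylsilyl ether of 16
Product: 21 2-[4-hydroxy-4,6-dimethyl-5-[(3S)-5-(tert-butyldiphenylsilyloxy)-3-methylpentyl]-6-vinylcyclohex-2-en-1-yl]-2-methylpropanoic acid (5α-H and 8α-OH), via silyl ketene acetal 19 (not isolated), via bis-silyl ester 20 (not isolated)
Conditions: LiN(iPr)2, Me3SiCl/Et3N, THF, −78 °C → rt → 65 °C; citric acid, MeOH/H2O
Reagents that add atoms: none
Why: Ireland–Claisen rearrangement; the suprafacial [3,3] shift should deliver the ketene-acetal carbon (C4) to C5 on the β face where the C7–O bond stood, which sets 5α-H, creates the C4 quaternary centre and removes oxygen from C7 as the C6=C7 alkene; the ketene-acetal geometry is irrelevant because both substituents are methyl.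

Step 13
Reactants: 21 2-[4-hydroxy-4,6-dimethyl-5-[(3S)-5-(tert-butyldiphenylsilyloxy)-3-methylpentyl]-6-vinylcyclohex-2-en-1-yl]-2-methylpropanoic acid
Product: 23 vinyl ketone of 21 (CO2H replaced by C(=O)CH=CH2), via trilithium gem-diolate 22 (not isolated)
Conditions: CH2=CHLi (4 equiv), THF, −78 → 0 °C; inverse quench into aq. NH4Cl
Reagents that add atoms: vinyllithium, [Li]C=C
Why: Addition of an organolithium to a lithium carboxylate stops at the gem-diolate, which releases the ketone only on hydrolysis; the acid has no α-hydrogen, so enolisation cannot compete.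

Step 14
Reactants: 23 vinyl ketone of 21
Product: 24 (13S)-15-(tert-butyldiphenylsilyloxy)-8α-hydroxylabda-1,6-dien-3-one
Conditions: second-generation Grubbs catalyst (H2IMes)(PCy3)Cl2Ru=CHPh (5 mol%), CH2Cl2 (5 mM), 40 °C
Reagents that add atoms: none
Why: Ring-closing metathesis of the neopentylic vinyl group with the vinyl ketone closes ring A as a cyclohexenone with loss of ethene; the two arms are trans on C10 and C5, so the ring closes trans-fused, and the unstrained ring B alkene should stay out of the reaction.

Step 15
Reactants: 24 (13S)-15-(tert-butyldiphenylsilyloxy)-8α-hydroxylabda-1,6-dien-3-one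
Product: 25 (13S)-15-(tert-butyldiphenylsilyloxy)-8α-hydroxylabdan-3-one
Conditions: H2 (1 atm), 10% Pd/C, EtOAc, rt
Reagents that add atoms: none
Why: Heterogeneous hydrogenation of the enone C1=C2 and of the cis-disubstituted C6=C7; no stereocentre is formed, and neutral EtOAc is chosen to keep the tertiary allylic C–O bond from hydrogenolysis.

Step 16
Reactants: 25 (13S)-15-(tert-butyldiphenylsilyloxy)-8α-hydroxylabdan-3-one
Product: 27 (13S)-labdane-8α,15-diol, via C3 hydrazone 26 (not isolated)
Conditions: N2H4·H2O, KOH, diethylene glycol, 130 °C then 200 °C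
Reagents that add atoms: none
Why: Wolff–Kishner reduction (Huang–Minlon conditions), the standard removal of a 3-oxo group beside a 4,4-dimethyl centre; the tertiary alkoxide is inert, and the hot alkaline glycol is expected to cleave the primary silyl ether in the same operation.

Step 17
Reactants: 27 (13S)-labdane-8α,15-diol
Product: 29 (13S)-8α-hydroxylabdan-15-oic acid, via aldehyde 28 (not isolated)
Conditions: TEMPO (10 mol%), NaOCl (5 mol%), NaClO2, MeCN/phosphate buffer pH 6.7, 35 °C
Reagents that add atoms: sodium chlorite, [Na+].[O-]Cl=O
Why: Oxoammonium oxidation of the primary alcohol to the aldehyde and chlorite oxidation to the acid in one pot; the tertiary C8 alcohol cannot be oxidised and the near-neutral medium avoids its dehydration.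

Step 18
Reactants: 29 (13S)-8α-hydroxylabdan-15-oic acid
Product: 31 (5S,8R,9R,10S,13S)-8-acetoxylabdan-15-oic acid, via mixed anhydride 30 (not isolated)
Conditions: Ac2O, DMAP, Et3N, CH2Cl2, 40 °C; then aq. NaHCO3/THF, rt; acidify to pH 3
Reagents that add atoms: acetic anhydride, CC(=O)OC(C)=O
Why: DMAP-catalysed acetylation of the hindered equatorial tertiary alcohol; the carboxyl group is converted into a mixed anhydride that is hydrolysed in the work-up far faster than the tertiary acetate, and the basic medium disfavours elimination.

## Compound list

1 | (S)-citronellol | CC(C)=CCC[C@H](C)CCO | starting material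
2 | (3S)-1-(tert-butyldiphenylsilyloxy)-3,7-dimethyloct-6-ene | CC(C)=CCC[C@H](C)CCO[Si](c1ccccc1)(c1ccccc1)C(C)(C)C | intermediate
3 | secondary ozonide of 2 (3,3-dimethyl-1,2,4-trioxolane; epimers at the trioxolane CH; not isolated) | CC3(C)OOC(CC[C@H](C)CCO[Si](c1ccccc1)(c1ccccc1)C(C)(C)C)O3 | intermediate
4 | (4S)-6-(tert-butyldiphenylsilyloxy)-4-methylhexanal | O=CCC[C@H](C)CCO[Si](c1ccccc1)(c1ccccc1)C(C)(C)C | intermediate
5 | 2-(triphenylphosphoranylidene)propanal | CC(C=O)=P(c1ccccc1)(c1ccccc1)c1ccccc1 | starting material
6 | (2E,6S)-8-(tert-butyldiphenylsilyloxy)-2,6-dimethyloct-2-enal | O=C/C(C)=C/CC[C@H](C)CCO[Si](c1ccccc1)(c1ccccc1)C(C)(C)C | intermediate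
7 | but-3-en-2-one | CC(=O)C=C | starting material
8 | 2-(triisopropylsilyloxy)buta-1,3-diene | C=CC(=C)O[Si](C(C)C)(C(C)C)C(C)C | intermediate
9 | (1S,6S)-6-[(3S)-5-(tert-butyldiphenylsilyloxy)-3-methylpentyl]-1-methyl-4-(triisopropylsilyloxy)cyclohex-3-ene-1-carbaldehyde | O=C[C@@]1(C)CC=C(O[Si](C(C)C)(C(C)C)C(C)C)C[C@@H]1CC[C@H](C)CCO[Si](c1ccccc1)(c1ccccc1)C(C)(C)C | intermediate
10 | 4-methyl-5-[(3S)-5-(tert-butyldiphenylsilyloxy)-3-methylpentyl]-1-(triisopropylsilyloxy)-4-vinylcyclohex-1-ene (methyl and side chain cis; 10α-vinyl) | C=C[C@@]1(C)CC=C(O[Si](C(C)C)(C(C)C)C(C)C)C[C@@H]1CC[C@H](C)CCO[Si](c1ccccc1)(c1ccccc1)C(C)(C)C | intermediate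
11 | 4-methyl-5-[(3S)-5-(tert-butyldiphenylsilyloxy)-3-methylpentyl]-4-vinylcyclohex-2-en-1-one (C7 ketone, C5=C6; methyl and side chain cis) | C=C[C@@]1(C)C=CC(=O)C[C@@H]1CC[C@H](C)CCO[Si](c1ccccc1)(c1ccccc1)C(C)(C)C | intermediate
12 | lithium dienolate of 11 (C7–OLi, C7=C8; not isolated) | C=C[C@@]1(C)C=CC(O[Li])=C[C@@H]1CC[C@H](C)CCO[Si](c1ccccc1)(c1ccccc1)C(C)(C)C | intermediate
13 | 4,6-dimethyl-5-[(3S)-5-(tert-butyldiphenylsilyloxy)-3-methylpentyl]-4-vinylcyclohex-2-en-1-one (C8 epimers) | C=C[C@@]1(C)C=CC(=O)C(C)[C@@H]1CC[C@H](C)CCO[Si](c1ccccc1)(c1ccccc1)C(C)(C)C | intermediate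
14 | potassium dienolate of 13 (C7–OK, C7=C8; not isolated) | C=C[C@@]1(C)C=CC(O[K])=C(C)[C@@H]1CC[C@H](C)CCO[Si](c1ccccc1)(c1ccccc1)C(C)(C)C | intermediate
15 | 6-hydroxy-4,6-dimethyl-5-[(3S)-5-(tert-butyldiphenylsilyloxy)-3-methylpentyl]-4-vinylcyclohex-2-en-1-one (8α-OH, 8β-CH3; hydroxyl trans to the side chain) | C=C[C@@]1(C)C=CC(=O)[C@@](C)(O)[C@@H]1CC[C@H](C)CCO[Si](c1ccccc1)(c1ccccc1)C(C)(C)C | intermediate
16 | 4,6-dimethyl-5-[(3S)-5-(tert-butyldiphenylsilyloxy)-3-methylpentyl]-4-vinylcyclohex-2-ene-1,6-diol (7β-OH cis to the side chain, 8α-OH trans) | C=C[C@@]1(C)C=C[C@H](O)[C@@](C)(O)[C@@H]1CC[C@H](C)CCO[Si](c1ccccc1)(c1ccccc1)C(C)(C)C | intermediate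
17 | 2-methylpropanoyl chloride (isobutyryl chloride) | CC(C)C(Cl)=O | starting material
18 | 7β-(2-methylpropanoyloxy) 8α-trimethylsilyl ether of 16 | C=C[C@@]1(C)C=C[C@H](OC(=O)C(C)C)[C@@](C)(O[Si](C)(C)C)[C@@H]1CC[C@H](C)CCO[Si](c1ccccc1)(c1ccccc1)C(C)(C)C | intermediate
19 | trimethylsilyl ketene acetal of 18 (not isolated) | C=C[C@@]1(C)C=C[C@H](OC(O[Si](C)(C)C)=C(C)C)[C@@](C)(O[Si](C)(C)C)[C@@H]1CC[C@H](C)CCO[Si](c1ccccc1)(c1ccccc1)C(C)(C)C | intermediate
20 | trimethylsilyl ester 8-O-trimethylsilyl ether of 21 (not isolated) | C=C[C@@]1(C)[C@H](C(C)(C)C(=O)O[Si](C)(C)C)C=C[C@@](C)(O[Si](C)(C)C)[C@@H]1CC[C@H](C)CCO[Si](c1ccccc1)(c1ccccc1)C(C)(C)C | intermediate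
21 | 2-[4-hydroxy-4,6-dimethyl-5-[(3S)-5-(tert-butyldiphenylsilyloxy)-3-methylpentyl]-6-vinylcyclohex-2-en-1-yl]-2-methylpropanoic acid (5α-H, C4 β; 8α-OH; 10α-vinyl) | C=C[C@@]1(C)[C@H](C(C)(C)C(=O)O)C=C[C@@](C)(O)[C@@H]1CC[C@H](C)CCO[Si](c1ccccc1)(c1ccccc1)C(C)(C)C | intermediate
22 | trilithium gem-diolate adduct of 21 and vinyllithium (not isolated) | C=C[C@@]1(C)[C@H](C(C)(C)C(O[Li])(O[Li])C=C)C=C[C@@](C)(O[Li])[C@@H]1CC[C@H](C)CCO[Si](c1ccccc1)(c1ccccc1)C(C)(C)C | intermediate
23 | vinyl ketone of 21: 4-[ring B C5]-4-methylpent-1-en-3-one, otherwise as 21 | C=C[C@@]1(C)[C@H](C(C)(C)C(=O)C=C)C=C[C@@](C)(O)[C@@H]1CC[C@H](C)CCO[Si](c1ccccc1)(c1ccccc1)C(C)(C)C | intermediate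
24 | (13S)-15-(tert-butyldiphenylsilyloxy)-8α-hydroxylabda-1,6-dien-3-one (5α-H, 9α-H, 10β-CH3) | O[C@]1(C)C=C[C@H]2C(C)(C)C(=O)C=C[C@]2(C)[C@H]1CC[C@H](C)CCO[Si](c1ccccc1)(c1ccccc1)C(C)(C)C | intermediate
25 | (13S)-15-(tert-butyldiphenylsilyloxy)-8α-hydroxylabdan-3-one | O[C@]1(C)CC[C@H]2C(C)(C)C(=O)CC[C@]2(C)[C@H]1CC[C@H](C)CCO[Si](c1ccccc1)(c1ccccc1)C(C)(C)C | intermediate
26 | C3 hydrazone of 25 (not isolated) | O[C@]1(C)CC[C@H]2C(C)(C)C(=NN)CC[C@]2(C)[C@H]1CC[C@H](C)CCO[Si](c1ccccc1)(c1ccccc1)C(C)(C)C | intermediate
27 | (13S)-labdane-8α,15-diol | O[C@]1(C)CC[C@H]2C(C)(C)CCC[C@]2(C)[C@H]1CC[C@H](C)CCO | intermediate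
28 | (13S)-8α-hydroxylabdan-15-al (not isolated) | O[C@]1(C)CC[C@H]2C(C)(C)CCC[C@]2(C)[C@H]1CC[C@H](C)CC=O | intermediate
29 | (13S)-8α-hydroxylabdan-15-oic acid | O[C@]1(C)CC[C@H]2C(C)(C)CCC[C@]2(C)[C@H]1CC[C@H](C)CC(=O)O | intermediate
30 | mixed acetic anhydride of 31 at C15 (not isolated) | CC(=O)O[C@]1(C)CC[C@H]2C(C)(C)CCC[C@]2(C)[C@H]1CC[C@H](C)CC(=O)OC(C)=O | intermediate
31 | (5S,8R,9R,10S,13S)-8-acetoxylabdan-15-oic acid | CC(=O)O[C@]1(C)CC[C@H]2C(C)(C)CCC[C@]2(C)[C@H]1CC[C@H](C)CC(=O)O | target

## Step count and least certain steps

Total: 18 steps. Longest linear sequence: 17 steps (steps 1–3 and 5–18 from 1); step 4 is a one-step branch.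

**Step 5 (key step).** The β-substituted enal may add too slowly at the low temperature the catalyst needs, and raising the temperature risks erosion of facial selectivity and silyl transfer or aldol-type attack at the formyl group. Fallback, setting out from 6:
- The enal is combined with the far more nucleophilic (E)-1-(dimethylamino)-3-(tert-butyldimethylsilyloxy)buta-1,3-diene, which needs no strong Lewis acid. The catalyst is a chiral salen complex of trivalent chromium, (salen)CrSbF6 (salen = N,N'-bis(3,5-di-tert-butylsalicylidene)cyclohexane-1,2-diamine dianion, enantiomer chosen for the same face).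
- The same two bonds form and give the amino silyl enol ether cycloadduct F1.
- Dilute HCl in THF hydrolyses the enol ether and eliminates dimethylamine, giving the formyl enone F2.
- Methylenation of the formyl group with Ph3P=CH2 at −78 °C, where the aldehyde reacts ahead of the enone, comes back to the route at 11.

**Step 12.** The [3,3] shift has to join a carbon that becomes quaternary to C5 beside the quaternary C10. It may be so slow that fragmentation of the ketene acetal or C-silylation takes over on heating. Fallback, setting out from 16:
- Propanoyl chloride and then N-(trimethylsilyl)imidazole give the 7β-propanoate 8α-trimethylsilyl ether F3.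
- Its Ireland–Claisen rearrangement now forms only a tertiary carbon next to C5 and gives, after citric acid work-up, the 2-substituted propanoic acid F4 (C4 epimers).
- Deprotonation with LiN(iPr)2 (3 equiv) to the carboxylate enediolate and C-methylation with MeI adds the second methyl group and comes back to the route at 21.

**Step 10.** Hydride delivery may show poor facial selectivity or favour the β face, which would give the 7α-alcohol and, after step 12, the cis ring fusion. Fallback, setting out from 15: the reduction is taken to the 7α-epimeric diol F5, which is esterified with 2-methylpropanoic acid under Mitsunobu conditions (PPh3, diisopropyl azodicarboxylate) with inversion at C7 and then silylated with N-(trimethylsilyl)imidazole. This comes back to the route at 18.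

**Step 13.** Addition to the hindered carboxylate may stall, or ketone released early may take up a second vinyl group in 1,2 or 1,4 fashion. Fallback, setting out from 21:
- MeLi (4 equiv) gives the methyl ketone F6.
- OsO4 (cat.)/NaIO4 with 2,6-lutidine cleaves the monosubstituted vinyl group in preference to the hindered ring alkene and gives the keto aldehyde F7.
- KOH in MeOH closes ring A by intramolecular aldol condensation and comes back to the route at 24.

**Step 18.** Acylation of the hindered tertiary hydroxyl may be incomplete while the carboxyl group consumes reagent, and forcing it risks loss of acetic acid from C8 to an alkene. Fallback, setting out from 27: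
- Both hydroxyls are acetylated with AcCl/N,N-dimethylaniline before any acid is present, giving the diacetate F8.
- K2CO3 in MeOH removes only the primary acetate and gives the acetoxy alcohol F9.
- The oxidation of step 17 then comes back to the route at 31.

## Further compounds

F1 | step 5 | 2-(dimethylamino)-1-methyl-4-(tert-butyldimethylsilyloxy)-6-[(3S)-5-(tert-butyldiphenylsilyloxy)-3-methylpentyl]cyclohex-3-ene-1-carbaldehyde (C9 and C10 as in 9; amino-bearing carbon not controlled, lost in the next operation) | O=C[C@@]1(C)C(N(C)C)C=C(O[Si](C)(C)C(C)(C)C)C[C@@H]1CC[C@H](C)CCO[Si](c1ccccc1)(c1ccccc1)C(C)(C)C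
F2 | step 5 | 1-methyl-4-oxo-6-[(3S)-5-(tert-butyldiphenylsilyloxy)-3-methylpentyl]cyclohex-2-ene-1-carbaldehyde (methyl and side chain cis) | O=C[C@@]1(C)C=CC(=O)C[C@@H]1CC[C@H](C)CCO[Si](c1ccccc1)(c1ccccc1)C(C)(C)C
F3 | step 12 | 7β-propanoate 8α-trimethylsilyl ether of 16 | C=C[C@@]1(C)C=C[C@H](OC(=O)CC)[C@@](C)(O[Si](C)(C)C)[C@@H]1CC[C@H](C)CCO[Si](c1ccccc1)(c1ccccc1)C(C)(C)C
F4 | step 12 | 2-[4-hydroxy-4,6-dimethyl-5-[(3S)-5-(tert-butyldiphenylsilyloxy)-3-methylpentyl]-6-vinylcyclohex-2-en-1-yl]propanoic acid (ring centres as in 21; C4 epimers) | C=C[C@@]1(C)[C@H](C(C)C(=O)O)C=C[C@@](C)(O)[C@@H]1CC[C@H](C)CCO[Si](c1ccccc1)(c1ccccc1)C(C)(C)C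
F5 | step 10 | 7α-epimer of diol 16 (7α-OH, 8α-OH) | C=C[C@@]1(C)C=C[C@@H](O)[C@@](C)(O)[C@@H]1CC[C@H](C)CCO[Si](c1ccccc1)(c1ccccc1)C(C)(C)C
F6 | step 13 | methyl ketone of 21 (CO2H replaced by C(=O)CH3) | C=C[C@@]1(C)[C@H](C(C)(C)C(C)=O)C=C[C@@](C)(O)[C@@H]1CC[C@H](C)CCO[Si](c1ccccc1)(c1ccccc1)C(C)(C)C
F7 | step 13 | keto aldehyde: F6 with the C10 vinyl group cleaved to formyl | O=C[C@@]1(C)[C@H](C(C)(C)C(C)=O)C=C[C@@](C)(O)[C@@H]1CC[C@H](C)CCO[Si](c1ccccc1)(c1ccccc1)C(C)(C)C
F8 | step 18 | (13S)-labdane-8α,15-diyl diacetate | CC(=O)O[C@]1(C)CC[C@H]2C(C)(C)CCC[C@]2(C)[C@H]1CC[C@H](C)CCOC(C)=O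
F9 | step 18 | (13S)-8α-acetoxylabdan-15-ol | CC(=O)O[C@]1(C)CC[C@H]2C(C)(C)CCC[C@]2(C)[C@H]1CC[C@H](C)CCO
A1 | alternative 1 | methyl (13S)-8-oxo-17-norlabd-2-en-15-oate | O=C1CC[C@H]2C(C)(C)C=CC[C@]2(C)[C@H]1CC[C@H](C)CC(=O)OC
A2 | alternative 2 | trans-fused 4,4,10-trimethyldecal-6-en-8-one (labdane numbering; 5α-H, 10β-CH3; 17-nor, C9 unsubstituted) | O=C1C=C[C@H]2C(C)(C)CCC[C@]2(C)C1
A3 | alternative 3 | methyl 8α-hydroxy-13,14,15,16-tetranorlabdan-12-oate | O[C@]1(C)CC[C@H]2C(C)(C)CCC[C@]2(C)[C@H]1CC(=O)OC
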